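**Retrosynthetic overview**
- The target is reached from a fully protected diaryl ether benzoate by unmasking only: dioxolane to ketone, methyl ester to acid, two benzyl ethers to phenols.
- The strategy rests on ring B, numbered as the benzoic acid: the methoxy carbon C4 is para to the carboxyl carbon C1 and lies between the two ring CH groups C3 and C5. C4–C5 therefore comes from 1,1-dimethoxyethene; C3(H), C2(OAr), C1(CO2Me) and C6(masked acyl) are C3, C4, C5 and C6 of a 2-pyrone-5-carboxylate, whose O1–C2 unit leaves as CO2.
- The crowded diaryl ether C–O bond is cut at the pyrone stage: the ring A phenol displaces chloride from C4 of a 4-chloro-2-pyrone by addition–elimination.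
- The pyrone comes from dimethyl 3-oxoglutarate, C-acylated with the dioxolane-protected 2-oxohexanoyl chloride and then lactonized; the ring A phenol comes from olivetol by benzylation, formylation and Baeyer–Villiger oxidation.
- Ring order: ring A is bought, the pyrone ring is closed by lactonization, and the pyrone is then converted into carbocyclic ring B by cycloaddition.

Key step: step 12

Remark on the chemistry: the target has no stereocentre. As a 2-acylbenzoic acid it can equilibrate with its cyclic 3-hydroxyphthalide tautomer; it is treated here in the open keto acid form of the given structure. Pyrone positions follow normal 2-pyrone numbering (O1, C2 = lactone carbonyl).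

Step 1
Reactants: 1 olivetol (5-pentylbenzene-1,3-diol)
Product: 2 1,3-bis(benzyloxy)-5-pentylbenzene
Conditions: BnBr (2.4 equiv), K2CO3, DMF, 60 °C
Reagents that add atoms: benzyl bromide, BrCc1ccccc1
Why: Williamson O-alkylation of both phenoxides under carbonate in a dipolar aprotic solvent, where O-alkylation of the resorcinol should dominate over C-alkylation.

Step 2
Reactants: 2 1,3-bis(benzyloxy)-5-pentylbenzene
Product: 3 2,4-bis(benzyloxy)-6-pentylbenzaldehyde
Conditions: POCl3, DMF, 0 to 70 °C; then aq. NaOAc
Reagents that add atoms: N,N-dimethylformamide, CN(C)C=O (formyl carbon); water, O (formyl oxygen, on hydrolysis of the iminium salt)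
Why: Vilsmeier–Haack formylation should go to the ring position next to the pentyl chain, which is ortho to one benzyloxy group and para to the other, because the site between the two ethers is the most crowded for the bulky chloroiminium electrophile.

Step 3
Reactants: 3 2,4-bis(benzyloxy)-6-pentylbenzaldehyde
Product: 5 2,4-bis(benzyloxy)-6-pentylphenol, via aryl formate 4 (not isolated)
Conditions: mCPBA, CH2Cl2, 0 °C to rt; aq. NaHCO3 wash; then K2CO3 (cat.), MeOH, rt
Reagents that add atoms: mCPBA (3-chloroperoxybenzoic acid), OOC(=O)c1cccc(Cl)c1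
Why: Baeyer–Villiger (Dakin-type) oxidation in which the electron-rich aryl group with ortho and para alkoxy donors migrates in preference to hydride, followed by mild methanolysis of the formate that leaves the benzyl ethers untouched.

Step 4
Reactants: 6 ethyl 2-oxohexanoate
Product: 7 ethyl 2-butyl-1,3-dioxolane-2-carboxylate
Conditions: Me3SiOCH2CH2OSiMe3, Me3SiOTf (cat.), CH2Cl2, −78 to −20 °C; pyridine quench
Reagents that add atoms: 1,2-bis(trimethylsilyloxy)ethane, C[Si](C)(C)OCCO[Si](C)(C)C
Why: Noyori ketalization converts the activated ketone of the α-keto ester into the dioxolane under aprotic conditions, avoiding the transesterification that free ethylene glycol and acid could cause.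

Step 5
Reactants: 7 ethyl 2-butyl-1,3-dioxolane-2-carboxylate
Product: 8 sodium 2-butyl-1,3-dioxolane-2-carboxylate
Conditions: NaOH (1.0 equiv), MeOH/H2O, rt; evaporate, dry azeotropically with toluene
Reagents that add atoms: sodium hydroxide, [Na+].[OH-]
Why: Ester saponification to which the ketal is inert; isolating the sodium salt keeps the α-ketal acid away from acid and prepares an HCl-free chlorination.

Step 6
Reactants: 8 sodium 2-butyl-1,3-dioxolane-2-carboxylate
Product: 9 2-butyl-1,3-dioxolane-2-carbonyl chloride
Conditions: (COCl)2 (1.05 equiv), pyridine (cat.), Et2O, 0 °C; filter, concentrate cold, use at once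
Reagents that add atoms: oxalyl chloride, ClC(=O)C(=O)Cl
Why: Acyl chloride formation from a carboxylate salt through the mixed oxalyl anhydride releases only NaCl, CO and CO2, so no HCl is present to open the dioxolane, and cold immediate use limits decarbonylation of the α,α-dialkoxy acyl chloride.

Step 7
Reactants: 9 2-butyl-1,3-dioxolane-2-carbonyl chloride; 10 dimethyl 3-oxoglutarate
Product: 11 dimethyl 2-(2-butyl-1,3-dioxolane-2-carbonyl)-3-oxopentanedioate
Conditions: MgCl2 (1.0 equiv), pyridine (2.0 equiv), CH2Cl2, 0 °C; then 9, 0 °C to rt; cold aq. citric acid work-up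
Reagents that add atoms: none
Why: Magnesium-mediated soft enolization and C-acylation of a β-keto ester (Rathke conditions), in which chelation favours C- over O-acylation and the more acidic tricarbonyl product, held as its magnesium chelate, should resist a second acylation.

Step 8
Reactants: 11 dimethyl 2-(2-butyl-1,3-dioxolane-2-carbonyl)-3-oxopentanedioate
Product: 12 methyl 6-(2-butyl-1,3-dioxolan-2-yl)-4-hydroxy-2-oxo-2H-pyran-5-carboxylate
Conditions: DBU (1.2 equiv), toluene, 80 °C; cold aq. NaH2PO4 work-up
Reagents that add atoms: none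
Why: Base-promoted enol lactonization in which the enol oxygen of the newly introduced acyl ketone attacks the distal ester, the only closure that gives a six-membered ring, driven by loss of methanol and formation of the stabilized 4-hydroxy-2-pyrone anion.

Step 9
Reactants: 12 methyl 6-(2-butyl-1,3-dioxolan-2-yl)-4-hydroxy-2-oxo-2H-pyran-5-carboxylate
Product: 13 methyl 6-(2-butyl-1,3-dioxolan-2-yl)-4-chloro-2-oxo-2H-pyran-5-carboxylate
Conditions: POCl3 (3 equiv), Et3N (1.5 equiv), MeCN, 60 °C; ice-water quench
Reagents that add atoms: phosphoryl chloride, O=P(Cl)(Cl)Cl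
Why: Activation of the vinylogous acid as its dichlorophosphate and addition–elimination of chloride at C4 is the established route from 4-hydroxy- to 4-chloro-2-pyrones; a DMF-derived chloroiminium reagent is avoided because it would also formylate C3, and the amine buffer protects the dioxolane.

Step 10
Reactants: 5 2,4-bis(benzyloxy)-6-pentylphenol; 13 methyl 6-(2-butyl-1,3-dioxolan-2-yl)-4-chloro-2-oxo-2H-pyran-5-carboxylate
Product: 14 methyl 4-[2,4-bis(benzyloxy)-6-pentylphenoxy]-6-(2-butyl-1,3-dioxolan-2-yl)-2-oxo-2H-pyran-5-carboxylate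
Conditions: Cs2CO3, MeCN, 0 °C to rt
Reagents that add atoms: none
Why: Nucleophilic vinylic substitution (addition–elimination) of the phenoxide at C4, the β-carbon of the lactone carbonyl, is made irreversible by loss of chloride, whereas addition at the hindered C6 or at the lactone carbonyl can revert by expelling the phenoxide.

Step 11
Reactants: 15 bromoacetaldehyde dimethyl acetal (2-bromo-1,1-dimethoxyethane)
Product: 16 1,1-dimethoxyethene
Conditions: KOtBu, neat, 120–150 °C, product distilled out and fractionated
Reagents that add atoms: none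
Why: E2 dehydrobromination of a β-bromo acetal with a hindered alkoxide is the classical ketene acetal synthesis, and continuous distillation removes the sensitive product from the base.

Step 12
Reactants: 14 methyl 4-[2,4-bis(benzyloxy)-6-pentylphenoxy]-6-(2-butyl-1,3-dioxolan-2-yl)-2-oxo-2H-pyran-5-carboxylate; 16 1,1-dimethoxyethene
Product: 19 methyl 2-[2,4-bis(benzyloxy)-6-pentylphenoxy]-6-(2-butyl-1,3-dioxolan-2-yl)-4-methoxybenzoate, via bridged lactone cycloadduct 17 (not isolated), via cyclohexadiene dimethyl ketal 18 (not isolated)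
Conditions: 16 (8 equiv), toluene, sealed tube, 110 °C
Reagents that add atoms: none
Why: The electron-rich CH2 terminus of the ketene acetal should add to pyrone C6 (β to the 5-ester and δ to the lactone carbonyl), and the resulting dienolate closes from C3 onto the dimethoxycarbenium carbon, an asynchronous inverse-electron-demand Diels–Alder reaction that gives bridged lactone 17; cycloreversion then expels CO2 to give diene 18, and 1,2-elimination of methanol from its ketal carbon and the neighbouring CH2 aromatizes the ring. The closest known reaction type is the cycloaddition of alkyl 2-pyrone-5-carboxylates (coumalates) with ketene acetals, which gives 4-alkoxybenzoates after loss of CO2 and alcohol. Ring B is closed by intermolecular [4+2] cycloaddition, forming the CH2–C6 and C(OMe)2–C3 bonds of a six-membered carbocycle on the pyrone diene, whose O1–C2 bridge is then extruded. The two bridgehead centres of 17 arise as a racemic pair fixed by the bicyclic frame and are erased on aromatization, so no stereocentre has to be controlled. The step needs regioselective bonding of the acetal CH2 to C6 rather than to C3, C4 or C5: the 5-ester and the lactone carbonyl together polarize C6, the aryloxy donor lowers the acceptor character of C4, and the dioxolane masks a ketone that would otherwise activate C5 or act as a heterodiene, so the methoxy group ends para to the ester carbon. The aryloxy-bearing carbon stays sp2 from 14 to 19, so only methanol, and not the aryloxide, can be lost in the aromatization.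

Step 13
Reactants: 19 methyl 2-[2,4-bis(benzyloxy)-6-pentylphenoxy]-6-(2-butyl-1,3-dioxolan-2-yl)-4-methoxybenzoate
Product: 20 methyl 2-[2,4-bis(benzyloxy)-6-pentylphenoxy]-4-methoxy-6-pentanoylbenzoate
Conditions: 2 M aq. HCl, THF, 50 °C
Reagents that add atoms: water, O
Why: Acid-catalysed ketal hydrolysis through an aryl-stabilized oxocarbenium ion, to which the benzyl ethers and the diaryl ether are inert; any 3-alkoxyphthalide pseudo-ester formed by participation of the neighbouring ester converges on the same keto acid in step 14.

Step 14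
Reactants: 20 methyl 2-[2,4-bis(benzyloxy)-6-pentylphenoxy]-4-methoxy-6-pentanoylbenzoate
Product: 21 2-[2,4-bis(benzyloxy)-6-pentylphenoxy]-4-methoxy-6-pentanoylbenzoic acid
Conditions: LiOH (5 equiv), THF/MeOH/H2O, 50 °C; then 1 M HCl to pH 3
Reagents that add atoms: lithium hydroxide, [Li+].[OH-]
Why: Saponification of the doubly ortho-substituted benzoate is assisted by the neighbouring ketone, whose hydroxide adduct attacks the ester intramolecularly and passes through a hydroxyphthalide that opens to the keto carboxylate; the aqueous medium favours this over Claisen closure to an indanedione.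

Step 15
Reactants: 21 2-[2,4-bis(benzyloxy)-6-pentylphenoxy]-4-methoxy-6-pentanoylbenzoic acid
Product: 22 2-(2,4-dihydroxy-6-pentylphenoxy)-4-methoxy-6-pentanoylbenzoic acid (target CNP0189595.0)
Conditions: H2 (1 atm), Pd/C (10% palladium on carbon), EtOAc, rt, stopped when debenzylation is complete
Reagents that add atoms: none
Why: Hydrogenolysis of aryl benzyl ethers on palladium is fast at ambient pressure, so the aryl ketone, the diaryl ether and the acid should survive if the reaction is stopped at full conversion.

**Compound list**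
1 | olivetol (5-pentylbenzene-1,3-diol) | CCCCCc1cc(O)cc(O)c1 | starting material
2 | 1,3-bis(benzyloxy)-5-pentylbenzene | CCCCCc1cc(OCc2ccccc2)cc(OCc2ccccc2)c1 | intermediate
3 | 2,4-bis(benzyloxy)-6-pentylbenzaldehyde | CCCCCc1cc(OCc2ccccc2)cc(OCc2ccccc2)c1C=O | intermediate
4 | 2,4-bis(benzyloxy)-6-pentylphenyl formate | CCCCCc1cc(OCc2ccccc2)cc(OCc2ccccc2)c1OC=O | intermediate
5 | 2,4-bis(benzyloxy)-6-pentylphenol | CCCCCc1cc(OCc2ccccc2)cc(OCc2ccccc2)c1O | intermediate
6 | ethyl 2-oxohexanoate | CCCCC(=O)C(=O)OCC | starting material
7 | ethyl 2-butyl-1,3-dioxolane-2-carboxylate | CCCCC1(OCCO1)C(=O)OCC | intermediate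
8 | sodium 2-butyl-1,3-dioxolane-2-carboxylate | CCCCC1(OCCO1)C(=O)[O-].[Na+] | intermediate
9 | 2-butyl-1,3-dioxolane-2-carbonyl chloride | CCCCC1(OCCO1)C(=O)Cl | intermediate
10 | dimethyl 3-oxoglutarate (dimethyl 3-oxopentanedioate) | COC(=O)CC(=O)CC(=O)OC | starting material
11 | dimethyl 2-(2-butyl-1,3-dioxolane-2-carbonyl)-3-oxopentanedioate | COC(=O)CC(=O)C(C(=O)OC)C(=O)C1(CCCC)OCCO1 | intermediate
12 | methyl 6-(2-butyl-1,3-dioxolan-2-yl)-4-hydroxy-2-oxo-2H-pyran-5-carboxylate | CCCCC1(OCCO1)C2=C(C(=O)OC)C(O)=CC(=O)O2 | intermediate
13 | methyl 6-(2-butyl-1,3-dioxolan-2-yl)-4-chloro-2-oxo-2H-pyran-5-carboxylate | CCCCC1(OCCO1)C2=C(C(=O)OC)C(Cl)=CC(=O)O2 | intermediate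
14 | methyl 4-[2,4-bis(benzyloxy)-6-pentylphenoxy]-6-(2-butyl-1,3-dioxolan-2-yl)-2-oxo-2H-pyran-5-carboxylate | CCCCCc1cc(OCc2ccccc2)cc(OCc2ccccc2)c1OC1=CC(=O)OC(C2(CCCC)OCCO2)=C1C(=O)OC | intermediate
15 | bromoacetaldehyde dimethyl acetal (2-bromo-1,1-dimethoxyethane) | COC(CBr)OC | starting material
16 | 1,1-dimethoxyethene | C=C(OC)OC | intermediate
17 | methyl 5-[2,4-bis(benzyloxy)-6-pentylphenoxy]-1-(2-butyl-1,3-dioxolan-2-yl)-8,8-dimethoxy-3-oxo-2-oxabicyclo[2.2.2]oct-5-ene-6-carboxylate (racemic, relative configuration fixed by the bicycle) | O=C1OC2(C3(CCCC)OCCO3)CC(OC)(OC)C1C(Oc1c(CCCCC)cc(OCc3ccccc3)cc1OCc1ccccc1)=C2C(=O)OC | intermediate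
18 | methyl 6-[2,4-bis(benzyloxy)-6-pentylphenoxy]-2-(2-butyl-1,3-dioxolan-2-yl)-4,4-dimethoxycyclohexa-1,5-diene-1-carboxylate | COC1(OC)CC(C2(CCCC)OCCO2)=C(C(=O)OC)C(Oc2c(CCCCC)cc(OCc3ccccc3)cc2OCc2ccccc2)=C1 | intermediate
19 | methyl 2-[2,4-bis(benzyloxy)-6-pentylphenoxy]-6-(2-butyl-1,3-dioxolan-2-yl)-4-methoxybenzoate | CCCCCc1cc(OCc2ccccc2)cc(OCc2ccccc2)c1Oc1cc(OC)cc(C2(CCCC)OCCO2)c1C(=O)OC | intermediate
20 | methyl 2-[2,4-bis(benzyloxy)-6-pentylphenoxy]-4-methoxy-6-pentanoylbenzoate | CCCCCc1cc(OCc2ccccc2)cc(OCc2ccccc2)c1Oc1cc(OC)cc(C(=O)CCCC)c1C(=O)OC | intermediate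
21 | 2-[2,4-bis(benzyloxy)-6-pentylphenoxy]-4-methoxy-6-pentanoylbenzoic acid | CCCCCc1cc(OCc2ccccc2)cc(OCc2ccccc2)c1Oc1cc(OC)cc(C(=O)CCCC)c1C(=O)O | intermediate
22 | 2-(2,4-dihydroxy-6-pentylphenoxy)-4-methoxy-6-pentanoylbenzoic acid | CCCCCc1cc(O)cc(O)c1Oc1cc(OC)cc(C(=O)CCCC)c1C(=O)O | target

**Step count**
Total: 15 steps. Longest linear sequence: 11 steps (6 to 22 through steps 4 to 10 and 12 to 15).

**Steps most likely to fail**

1. Step 12 (key step). Bond formation at C6 may be slow, because C6 carries a fully substituted carbon and the 4-aryloxy donor makes the pyrone less electrophilic. Oligomerization of the ketene acetal, or its addition–elimination at C4 with loss of the aryloxide, could then outrun the cycloaddition. The fallback sets out from 14 and comes back at 19. The two-carbon partner is changed from the sp2 ketene acetal to the sterically slimmer alkyne methoxyethyne F1, prepared from commercial chloroacetaldehyde dimethyl acetal by double elimination (loss of HCl and methanol) with NaNH2 in liquid NH3. Heating 14 with F1 in toluene in a sealed tube should give, by pyrone–alkyne Diels–Alder reaction with the same polarity-controlled orientation, methyl 5-[2,4-bis(benzyloxy)-6-pentylphenoxy]-1-(2-butyl-1,3-dioxolan-2-yl)-8-methoxy-3-oxo-2-oxabicyclo[2.2.2]octa-5,7-diene-6-carboxylate F2. Retro-Diels–Alder loss of CO2 from this bridged lactone delivers 19 directly, with no methanol elimination needed.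

2. Step 10. The hindered phenoxide may attack C6 or the lactone carbonyl and open the ring, or the vinylogous acid chloride may hydrolyse back to the hydroxypyrone, instead of clean substitution at C4. The fallback sets out from 10, 5 and 9 and comes back at 14; it forms the aryl–oxygen bond before the pyrone exists. Dehydration of 10 with 2-chloro-1,3-dimethylimidazolinium chloride and Et3N in CH2Cl2 gives the allene dimethyl penta-2,3-dienedioate F3. Base-catalysed oxa-Michael addition of phenol 5 (Et3N, CH2Cl2, rt) should give dimethyl 3-[2,4-bis(benzyloxy)-6-pentylphenoxy]pent-2-enedioate F4. Deprotonation of its CH2 with LiN(SiMe3)2 in THF at −78 °C and C-acylation with 9 gives dimethyl 3-[2,4-bis(benzyloxy)-6-pentylphenoxy]-4-(2-butyl-1,3-dioxolane-2-carbonyl)pent-2-enedioate F5. Enol lactonization of F5 with DBU in warm toluene, with loss of methanol, closes the pyrone and gives 14.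

3. Step 7. The α,α-dialkoxy acyl chloride may lose CO or open its dioxolane under the magnesium Lewis acid before the C–C bond forms, and O-acylation may compete with C-acylation. The fallback sets out from 8 and comes back at 11; it reverses which partner is the acyl donor, so that 9 is not needed. Careful acidification of 8 with one equivalent of cold aqueous HCl and extraction gives 2-butyl-1,3-dioxolane-2-carboxylic acid F6. 1,1'-Carbonyldiimidazole in THF converts it into the acyl imidazolide (2-butyl-1,3-dioxolan-2-yl)(1H-imidazol-1-yl)methanone F7. Masamune homologation with potassium methyl malonate and MgCl2 (THF/MeCN, rt to 50 °C) and decarboxylation give methyl 3-(2-butyl-1,3-dioxolan-2-yl)-3-oxopropanoate F8. C-acylation of the magnesium enolate of F8 (MgCl2, pyridine, CH2Cl2, 0 °C) with commercial methyl malonyl chloride then gives 11.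

**Further compounds**
F1 | step 12 | methoxyethyne | COC#C
F2 | step 12 | methyl 5-[2,4-bis(benzyloxy)-6-pentylphenoxy]-1-(2-butyl-1,3-dioxolan-2-yl)-8-methoxy-3-oxo-2-oxabicyclo[2.2.2]octa-5,7-diene-6-carboxylate (racemic) | O=C1OC2(C3(CCCC)OCCO3)C=C(OC)C1C(Oc1c(CCCCC)cc(OCc3ccccc3)cc1OCc1ccccc1)=C2C(=O)OC
F3 | step 10 | dimethyl penta-2,3-dienedioate | COC(=O)C=C=CC(=O)OC
F4 | step 10 | dimethyl 3-[2,4-bis(benzyloxy)-6-pentylphenoxy]pent-2-enedioate (E/Z mixture) | COC(=O)CC(Oc1c(CCCCC)cc(OCc2ccccc2)cc1OCc1ccccc1)=CC(=O)OC
F5 | step 10 | dimethyl 3-[2,4-bis(benzyloxy)-6-pentylphenoxy]-4-(2-butyl-1,3-dioxolane-2-carbonyl)pent-2-enedioate (E/Z mixture) | COC(=O)C=C(Oc1c(CCCCC)cc(OCc2ccccc2)cc1OCc1ccccc1)C(C(=O)OC)C(=O)C1(CCCC)OCCO1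
F6 | step 7 | 2-butyl-1,3-dioxolane-2-carboxylic acid | CCCCC1(OCCO1)C(=O)O
F7 | step 7 | (2-butyl-1,3-dioxolan-2-yl)(1H-imidazol-1-yl)methanone | CCCCC1(OCCO1)C(=O)n1ccnc1
F8 | step 7 | methyl 3-(2-butyl-1,3-dioxolan-2-yl)-3-oxopropanoate | CCCCC1(OCCO1)C(=O)CC(=O)OC
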